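The carbocycle (C4a, C5, C6, C7, C8, C8a) is disconnected into carbon monoxide (C5) and a cyclopropane (C6, C7, C8) attached to the enol-ether carbon C8a of a preformed dihydropyran. The key step exploits the unsubstituted trimethylene C6–C7–C8 lying between the C5 carbonyl and the C4a=C8a enol ether: a rhodium-catalysed [5+1] carbonylative ring expansion of the vinylcyclopropane forms C4a–C5 and C5–C6 in one operation and, after tautomerisation, delivers the vinylogous ester. Its precursor, a (2S,4R)-6-cyclopropyl-4-silyloxy-3,4-dihydro-2H-pyran, contains neither the carbonyl nor a six-membered carbocycle. C2 is set by asymmetric hydrogenation of a β-keto ester, C4 by a C2-controlled Luche reduction.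

Key step: step 8

Remark: atom numbers are those of the chromenone skeleton (O1, C2, C3, C4, C4a, C5, C6, C7, C8, C8a); the target is the (2S,4R) isomer with heptadecyl and hydroxyl cis on the pyran ring, and the enol ethers 10 and 11 are assumed to be handled on base-washed silica.

Step 1
Reactants: 1 octadecanoyl chloride (stearoyl chloride); 2 Meldrum's acid (2,2-dimethyl-1,3-dioxane-4,6-dione)
Product: 4 methyl 3-oxoicosanoate, via acyl Meldrum's acid 3 (not isolated)
Conditions: pyridine (2.2 equiv), CH2Cl2, 0 °C → rt; aq. HCl wash; then MeOH, reflux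
Reagents that add atoms: methanol, CO
Why: C-acylation of Meldrum's acid and alcoholysis of the acyl derivative with loss of acetone and CO2 is the standard two-carbon homologation of an acid chloride to a β-keto ester.

Step 2
Reactants: 4 methyl 3-oxoicosanoate
Product: 5 methyl (3S)-3-hydroxyicosanoate
Conditions: [RuCl(p-cymene)((S)-BINAP)]Cl (0.5 mol %), H2 (50 bar), MeOH/CH2Cl2, 50 °C
Reagents that add atoms: none
Why: Noyori asymmetric hydrogenation of a β-keto ester, in which the chelated ketone is reduced on the face dictated by (S)-BINAP, which for 3-oxoalkanoates gives the (S)-3-hydroxy ester and so sets C2 of the target.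

Step 3
Reactants: 5 methyl (3S)-3-hydroxyicosanoate
Product: 6 (3S)-3-hydroxy-N-methoxy-N-methylicosanamide
Conditions: MeNH(OMe)·HCl (2.5 equiv), iPrMgCl (6 equiv), THF, −20 → 0 °C
Reagents that add atoms: N,O-dimethylhydroxylamine hydrochloride, CNOC.Cl
Why: Weinreb amide formation by aminolysis of the ester with the chloromagnesium amide proceeds at low temperature on the magnesium alkoxide without affecting the carbinol centre.

Step 4
Reactants: 6 (3S)-3-hydroxy-N-methoxy-N-methylicosanamide; 7 ethynylcyclopropane
Product: 8 (5S)-1-cyclopropyl-5-hydroxydocos-1-yn-3-one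
Conditions: 7 (3.2 equiv), n-BuLi (3.0 equiv), THF, −78 °C; then 6, −78 → 0 °C; aq. NH4Cl
Reagents that add atoms: none
Why: Weinreb ketone synthesis, in which acylation of the lithium acetylide stops at the ketone stage because the chelated tetrahedral adduct survives until work-up, the extra acetylide serving to deprotonate the hydroxyl.

Step 5
Reactants: 8 (5S)-1-cyclopropyl-5-hydroxydocos-1-yn-3-one
Product: 9 (2S)-6-cyclopropyl-2-heptadecyl-2,3-dihydro-4H-pyran-4-one
Conditions: (Ph3P)AuCl (5 mol %), AgOTf (5 mol %), CH2Cl2, rt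
Reagents that add atoms: none
Why: 6-endo-dig hydroalkoxylation (cycloisomerisation) of the β-hydroxy ynone, in which monovalent gold activates the alkyne and the ketone polarises it so that the hydroxyl attacks the cyclopropyl-bearing carbon, C2 being untouched.

Step 6
Reactants: 9 (2S)-6-cyclopropyl-2-heptadecyl-2,3-dihydro-4H-pyran-4-one
Product: 10 (2S,4R)-6-cyclopropyl-2-heptadecyl-3,4-dihydro-2H-pyran-4-ol
Conditions: NaBH4, CeCl3·7H2O, MeOH/THF, −40 °C; aq. NaHCO3
Reagents that add atoms: none
Why: Luche 1,2-reduction, in which hydride adds axially to the half-chair enone and places the C4 hydroxyl pseudo-equatorial and cis to the pseudo-equatorial C2 heptadecyl group, so that C2 controls the new 4R centre.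

Step 7
Reactants: 10 (2S,4R)-6-cyclopropyl-2-heptadecyl-3,4-dihydro-2H-pyran-4-ol
Product: 11 tert-butyl{[(2S,4R)-6-cyclopropyl-2-heptadecyl-3,4-dihydro-2H-pyran-4-yl]oxy}dimethylsilane
Conditions: TBSCl, imidazole, DMF/CH2Cl2, 0 °C → rt
Reagents that add atoms: tert-butyldimethylsilyl chloride, CC(C)(C)[Si](C)(C)Cl
Why: imidazole-mediated silyl protection of the secondary allylic alcohol under non-acidic conditions masks the C4 hydroxyl for the carbonylation.

Step 8
Reactants: 11 tert-butyl{[(2S,4R)-6-cyclopropyl-2-heptadecyl-3,4-dihydro-2H-pyran-4-yl]oxy}dimethylsilane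
Product: 13 (2S,4R)-4-[(tert-butyldimethylsilyl)oxy]-2-heptadecyl-2,3,4,6,7,8-hexahydro-5H-chromen-5-one, via β,γ-unsaturated ketone 12 (not isolated)
Conditions: [Rh(cod)Cl]2 (5 mol %), dppp (10 mol %), AgOTf (10 mol %), 2,6-di-tert-butyl-4-methylpyridine (0.2 equiv), 4 Å MS, CO (1 atm), ClCH2CH2Cl, 85 °C; then DBU (0.2 equiv), rt
Reagents that add atoms: carbon monoxide, [C-]#[O+]
Why: Proposed new method: the closest known reaction type is the rhodium-catalysed [5+1] cycloaddition of vinylcyclopropanes with CO to cyclohexenones, established for hydrocarbon-substituted alkenes and extended here to an oxygen-substituted, ring-embedded alkene (a cyclopropyl enol ether), which as an electron-rich π-donor should bind cationic monovalent rhodium readily. Mechanism: alkene coordination, oxidative insertion of rhodium into a proximal cyclopropane C–C bond (the two are equivalent, so no regiochemical issue arises) to give an alkyl(2-alkoxyallyl) rhodacyclohexene, migratory insertion of CO into the Rh–CH2 bond, and acyl–allyl reductive elimination at C4a to give the β,γ-enone 12, which DBU tautomerises to the conjugated vinylogous ester 13. The carbocycle (C4a, C5, C6, C7, C8, C8a) is closed in a metal-templated [5+1] mode, the seven-membered acylrhodacycle contracting to the six-membered ring on C4a–C5 bond formation, the C5–C6 bond having been made by the CO insertion. No lasting stereocentre is created (C4a of 12 becomes trigonal in 13), and C2 and C4 are not touched. The selectivities needed are CO insertion before reductive elimination (otherwise the cyclopentene of a vinylcyclopropane rearrangement forms) and C–C coupling at the allyl terminus C4a, not at C8 (which would give a strained vinylcyclobutanone); the CO atmosphere and the preference for the six-membered ring secure them. The silyl ether blocks metal-mediated isomerisation of the allylic alcohol, and the hindered pyridine with molecular sieves suppresses acid-induced ionisation of the allylic C4–O bond.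

Step 9
Reactants: 13 (2S,4R)-4-[(tert-butyldimethylsilyl)oxy]-2-heptadecyl-2,3,4,6,7,8-hexahydro-5H-chromen-5-one
Product: 14 (2S,4R)-2-heptadecyl-4-hydroxy-2,3,4,6,7,8-hexahydro-5H-chromen-5-one
Conditions: HF·pyridine, pyridine, THF, 0 °C → rt
Reagents that add atoms: none
Why: fluoride-mediated desilylation in pyridine-buffered medium frees the C4 hydroxyl without touching the vinylogous ester or either stereocentre.

Compound list
1 | octadecanoyl chloride (stearoyl chloride) | CCCCCCCCCCCCCCCCCC(=O)Cl | starting material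
2 | Meldrum's acid (2,2-dimethyl-1,3-dioxane-4,6-dione) | CC1(C)OC(=O)CC(=O)O1 | starting material
3 | 5-(1-hydroxyoctadecylidene)-2,2-dimethyl-1,3-dioxane-4,6-dione (acyl Meldrum's acid) | CCCCCCCCCCCCCCCCCC(O)=C1C(=O)OC(C)(C)OC1=O | intermediate
4 | methyl 3-oxoicosanoate | CCCCCCCCCCCCCCCCCC(=O)CC(=O)OC | intermediate
5 | methyl (3S)-3-hydroxyicosanoate | CCCCCCCCCCCCCCCCC[C@H](O)CC(=O)OC | intermediate
6 | (3S)-3-hydroxy-N-methoxy-N-methylicosanamide | CCCCCCCCCCCCCCCCC[C@H](O)CC(=O)N(C)OC | intermediate
7 | ethynylcyclopropane (cyclopropylacetylene) | C#CC1CC1 | starting material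
8 | (5S)-1-cyclopropyl-5-hydroxydocos-1-yn-3-one | CCCCCCCCCCCCCCCCC[C@H](O)CC(=O)C#CC1CC1 | intermediate
9 | (2S)-6-cyclopropyl-2-heptadecyl-2,3-dihydro-4H-pyran-4-one | CCCCCCCCCCCCCCCCC[C@H]1CC(=O)C=C(C2CC2)O1 | intermediate
10 | (2S,4R)-6-cyclopropyl-2-heptadecyl-3,4-dihydro-2H-pyran-4-ol (2,4-cis) | CCCCCCCCCCCCCCCCC[C@H]1C[C@@H](O)C=C(C2CC2)O1 | intermediate
11 | tert-butyl{[(2S,4R)-6-cyclopropyl-2-heptadecyl-3,4-dihydro-2H-pyran-4-yl]oxy}dimethylsilane | CCCCCCCCCCCCCCCCC[C@H]1C[C@@H](O[Si](C)(C)C(C)(C)C)C=C(C2CC2)O1 | intermediate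
12 | (2S,4R)-4-[(tert-butyldimethylsilyl)oxy]-2-heptadecyl-2,3,4,4a,6,7-hexahydro-5H-chromen-5-one (C8=C8a enol ether, C4a epimers) | CCCCCCCCCCCCCCCCC[C@H]1C[C@@H](O[Si](C)(C)C(C)(C)C)C2C(=O)CCC=C2O1 | intermediate
13 | (2S,4R)-4-[(tert-butyldimethylsilyl)oxy]-2-heptadecyl-2,3,4,6,7,8-hexahydro-5H-chromen-5-one | CCCCCCCCCCCCCCCCC[C@H]1C[C@@H](O[Si](C)(C)C(C)(C)C)C2=C(CCCC2=O)O1 | intermediate
14 | (2S,4R)-2-heptadecyl-4-hydroxy-2,3,4,6,7,8-hexahydro-5H-chromen-5-one | CCCCCCCCCCCCCCCCC[C@H]1C[C@@H](O)C2=C(CCCC2=O)O1 | target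

Total step count: 9. Longest linear sequence: 9 steps (1 → 14).

Steps most likely to fail

1. Step 8. The cationic rhodium centre may ionise the allylic C4–O bond or trigger protonation of the enol ether instead of inserting into the cyclopropane. The rhodacycle may also collapse before CO uptake (ring expansion to a cyclopentene), or CO may saturate the metal so that the hindered trisubstituted alkene is never bound. The fallback uses known chemistry, an anionic ring closure in place of the carbonylation; it sets out from 6 and returns at 13. Amide 6 would be acylated by the lithium acetylide of hex-5-ynenitrile (n-BuLi, THF, −78 °C) to give (9S)-9-hydroxy-7-oxohexacos-5-ynenitrile F1. Cyclisation as in step 5 would give 4-[(6S)-6-heptadecyl-4-oxo-5,6-dihydro-4H-pyran-2-yl]butanenitrile F2. Electrophilic iodination of the vinylogous ester at its α-carbon (I2, pyridine, CH2Cl2) would give 4-[(6S)-6-heptadecyl-3-iodo-4-oxo-5,6-dihydro-4H-pyran-2-yl]butanenitrile F3. Luche reduction would give the cis alcohol 4-[(4R,6S)-6-heptadecyl-4-hydroxy-3-iodo-5,6-dihydro-4H-pyran-2-yl]butanenitrile F4, and TBSCl/imidazole the silyl ether 4-[(4R,6S)-4-[(tert-butyldimethylsilyl)oxy]-6-heptadecyl-3-iodo-5,6-dihydro-4H-pyran-2-yl]butanenitrile F5. Iodine–lithium exchange (t-BuLi, THF/Et2O, −100 °C) and 6-exo-dig attack of the C4a vinyllithium on the nitrile (Parham-type cyclisation), followed by mild aqueous hydrolysis of the imine, would form the C4a–C5 bond and give 13.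

2. Step 5. Activation of the alkyne by the (Ph3P)AuOTf π-acid may open the cyclopropane (homo-conjugate capture of the cyclopropyl-stabilised vinyl cation) or hydrate the alkyne instead of delivering the hydroxyl in the 6-endo sense. The fallback replaces π-acid catalysis by conjugate addition–elimination; it sets out from 8 and returns at 9. Diethylamine (EtOH, rt) would add to the ynone to give the enaminone (1E,5S)-1-cyclopropyl-1-(diethylamino)-5-hydroxydocos-1-en-3-one F6. CF3CO2H in CH2Cl2 would then promote attack of the hydroxyl on the iminium-activated β-carbon with loss of diethylamine to give 9.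

3. Step 4. The lithium alkoxide of 6 may aggregate and stall acyl transfer, or the acetylide may enolise the amide and expel the β-alkoxide (elimination to the unsaturated amide). The fallback uses a silyl-protected ester and Lewis-acid-mediated acylation in place of the amide dianion; it sets out from 5 and returns at 8. TBSCl/imidazole would give methyl (3S)-3-[(tert-butyldimethylsilyl)oxy]icosanoate F7. Lithium cyclopropylacetylide with BF3·OEt2 (THF, −78 °C) would convert the ester into (5S)-5-[(tert-butyldimethylsilyl)oxy]-1-cyclopropyldocos-1-yn-3-one F8, and HF·pyridine would then release 8.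

Further compounds
F1 | step 8 | (9S)-9-hydroxy-7-oxohexacos-5-ynenitrile | CCCCCCCCCCCCCCCCC[C@H](O)CC(=O)C#CCCCC#N
F2 | step 8 | 4-[(6S)-6-heptadecyl-4-oxo-5,6-dihydro-4H-pyran-2-yl]butanenitrile | CCCCCCCCCCCCCCCCC[C@H]1CC(=O)C=C(CCCC#N)O1
F3 | step 8 | 4-[(6S)-6-heptadecyl-3-iodo-4-oxo-5,6-dihydro-4H-pyran-2-yl]butanenitrile | CCCCCCCCCCCCCCCCC[C@H]1CC(=O)C(I)=C(CCCC#N)O1
F4 | step 8 | 4-[(4R,6S)-6-heptadecyl-4-hydroxy-3-iodo-5,6-dihydro-4H-pyran-2-yl]butanenitrile | CCCCCCCCCCCCCCCCC[C@H]1C[C@@H](O)C(I)=C(CCCC#N)O1
F5 | step 8 | 4-[(4R,6S)-4-[(tert-butyldimethylsilyl)oxy]-6-heptadecyl-3-iodo-5,6-dihydro-4H-pyran-2-yl]butanenitrile | CCCCCCCCCCCCCCCCC[C@H]1C[C@@H](O[Si](C)(C)C(C)(C)C)C(I)=C(CCCC#N)O1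
F6 | step 5 | (1E,5S)-1-cyclopropyl-1-(diethylamino)-5-hydroxydocos-1-en-3-one | CCCCCCCCCCCCCCCCC[C@H](O)CC(=O)/C=C(\C1CC1)N(CC)CC
F7 | step 4 | methyl (3S)-3-[(tert-butyldimethylsilyl)oxy]icosanoate | CCCCCCCCCCCCCCCCC[C@H](O[Si](C)(C)C(C)(C)C)CC(=O)OC
F8 | step 4 | (5S)-5-[(tert-butyldimethylsilyl)oxy]-1-cyclopropyldocos-1-yn-3-one | CCCCCCCCCCCCCCCCC[C@H](O[Si](C)(C)C(C)(C)C)CC(=O)C#CC1CC1
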